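**Assumptions (one line each)**
- 2-Methylhydroquinone is silylated at its less hindered OH, giving the 4-OTBS phenol (major isomer, separable).
- CIP: in the target, C2 of the chroman is R and the carbinol carbon is R. The SMILES patterns below carry this through. The 2-vinylchroman intermediate is labelled S only because CIP priorities change when vinyl becomes CH2CH2R.
- The enantiomer of the Pd ligand is chosen to give the S vinylchroman. (+)-Ipc2B-allyl (from (−)-α-pinene) is chosen to give Re-face attack, so the carbinol is R. The latter sense assignment rests on precedent models, and both senses should be confirmed by Mosher or chiral HPLC.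

**Retrosynthesis**
1. Remove the aryl TBS group. Disconnect C5–C6 by B-alkyl Suzuki coupling of the alkyl-9-BBN from (S)-2-vinylchroman **9** with the (E,E)-vinyl iodide **16**.
2. **16** comes from cross-metathesis prenylation of the allyl carbinol **15**. **15** comes from Brown asymmetric allylation of the dienal **14**. **14** comes from a Wittig reaction of iodo-aldehyde **12** with Ph3P=C(Me)CHO. **12** comes from the Negishi carboalumination product of pent-4-yn-1-ol.
3. The only ring is the chroman. It is formed in one step by Pd(II)/chiral-ligand oxidative (Wacker-type) oxa-cyclization of phenol **8**, which sets the quaternary C2. **8** is made from 2-methylhydroquinone by silylation, ortho-formylation, Wittig/hydrogenation to a ketone, then ethylidenation.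

**Route**

Step 1
Reactants: **1** 2-methylhydroquinone
Product: **2** 4-(TBSO)-2-methylphenol
Conditions: TBSCl, imidazole, CH2Cl2, 0 °C
Reagents that add atoms: TBSCl, CC(C)(C)[Si](C)(C)Cl
Why: Silylation by steric selection at the OH remote from the methyl leaves the OH next to CH3 free. That OH later becomes the ring oxygen. Reaction type: silyl ether protection.

Step 2
Reactants: **2**
Product: **3** 5-(TBSO)-2-hydroxy-3-methylbenzaldehyde
Conditions: MgCl2, Et3N, (CH2O)n, MeCN, 80 °C
Reagents that add atoms: paraformaldehyde, C=O
Why: The Mg phenoxide directs formylation to the only free ortho position (C6), which becomes C4a of the chroman. Reaction type: Casnati–Skattebøl ortho-formylation.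

Step 3
Reactants: **3**, **4** 1-(triphenylphosphoranylidene)propan-2-one
Product: **5** (E)-4-[5-(TBSO)-2-hydroxy-3-methylphenyl]but-3-en-2-one
Conditions: toluene, 80 °C
Reagents that add atoms: **4**, CC(=O)C=P(c1ccccc1)(c1ccccc1)c1ccccc1
Why: A stabilized ylide under neutral conditions gives the E-enone and leaves the free phenol and the silyl ether untouched. Reaction type: Wittig olefination.

Step 4
Reactants: **5**
Product: **6** 4-[5-(TBSO)-2-hydroxy-3-methylphenyl]butan-2-one
Conditions: H2 (1 atm), 10% Pd/C, EtOAc, rt
Reagents that add atoms: none
Why: The conjugated C=C is reduced selectively. The ketone and the aryl silyl ether survive. No stereocentre is involved. Reaction type: catalytic hydrogenation.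

Step 5
Reactants: **6**, **7** ethyltriphenylphosphonium bromide
Product: **8** (E)-2-[3-methylpent-3-en-1-yl]-4-(TBSO)-6-methylphenol, the cyclization substrate
Conditions: **7**, KOtBu (2.5 equiv), THF, 0 °C to rt; separate E/Z isomers by chromatography (AgNO3–silica)
Reagents that add atoms: **7**, CC[P+](c1ccccc1)(c1ccccc1)c1ccccc1.[Br-]
Why: Ethylidenation of the methyl ketone gives the trisubstituted alkene. One equivalent of base is used up by the phenol. The pure E isomer is needed because facial selectivity in the next step depends on alkene geometry. Reaction type: Wittig olefination.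

Step 6
Reactants: **8**
Product: **9** (S)-6-(TBSO)-2,8-dimethyl-2-vinylchroman
Conditions: Pd(TFA)2 (10 mol%), chiral N,N-ligand such as sparteine (20 mol%; the enantiomer chosen to give the S vinylchroman), O2 (1 atm), Ca(OH)2, 3 Å MS, toluene, 80 °C
Reagents that add atoms: none
Why: The phenoxide adds syn to the more substituted alkene carbon (6-exo) and Pd ends up on the carbon next to the new quaternary centre. β-Hydride elimination from the CH3 then gives the vinyl group. The chiral Pd catalyst selects the alkene face and sets C2. Reaction type: Pd(II)-catalysed enantioselective Wacker-type oxidative cyclization.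

Step 7
Reactants: **10** pent-4-yn-1-ol
Product: **11** (E)-5-iodo-4-methylpent-4-en-1-ol
Conditions: Me3Al, Cp2ZrCl2 (cat.), CH2Cl2, 0 °C to rt; then I2, THF, −30 °C
Reagents that add atoms: trimethylaluminum, C[Al](C)C; iodine, II
Why: Syn methylalumination puts Me on the internal carbon and Al on the terminal carbon. Iodinolysis then gives the E-trisubstituted vinyl iodide. The free OH is tolerated with excess Me3Al. Reaction type: Negishi Zr-catalysed carboalumination–iodination.

Step 8
Reactants: **11**
Product: **12** (E)-5-iodo-4-methylpent-4-enal
Conditions: Dess–Martin periodinane, NaHCO3, CH2Cl2, 0 °C to rt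
Reagents that add atoms: none
Why: Mild oxidation leaves the vinyl iodide untouched. Reaction type: DMP oxidation.

Step 9
Reactants: **12**, **13** 2-(triphenylphosphoranylidene)propanal
Product: **14** (2E,6E)-8-iodo-2,6-dimethylocta-2,6-dienal
Conditions: CH2Cl2 or toluene, 40–60 °C
Reagents that add atoms: **13**, CC(C=O)=P(c1ccccc1)(c1ccccc1)c1ccccc1
Why: The stabilized ylide builds the C10=C11 trisubstituted enal with high E-selectivity. The enal carbon becomes C12. Reaction type: Wittig olefination.

Step 10
Reactants: **14**
Product: **15** (R,E,E)-12-hydroxy allyl adduct, (R,2E,6E... ) i.e. 1-iodo-2,6-dimethyl-undeca-1,5,9-trien-... named as: (4E,8E,7R)-10-iodo-... see compound list for the SMILES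
Conditions: (+)-Ipc2B-allyl (from (−)-α-pinene), Et2O, −78 °C; then NaOH, H2O2
Reagents that add atoms: B-allyldiisopinocampheylborane, flat SMILES C=CCB(C1C(C)C2CC1C2(C)C)C1C(C)C2CC1C2(C)C (use the (+)-Ipc2B enantiomer)
Why: Chair Zimmerman–Traxler addition of the chiral allylborane to the Re face sets the R carbinol. Reaction type: Brown asymmetric allylation.

Step 11
Reactants: **15**
Product: **16** the prenyl carbinol vinyl iodide
Conditions: Hoveyda–Grubbs II (5 mol%), 2-methyl-2-butene (excess), CH2Cl2, 40 °C
Reagents that add atoms: 2-methyl-2-butene, CC=C(C)C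
Why: The unhindered terminal alkene reacts far faster than the trisubstituted alkenes or the vinyl iodide. Exchange with the trisubstituted partner gives the prenyl group and releases propene. The carbinol is not touched. Reaction type: olefin cross-metathesis.

Step 12
Reactants: **9**, **16**
Product: **17** TBS-protected sargachromanol C
Conditions: (a) 9-BBN, THF, 60 °C; (b) add **16**, Pd(dppf)Cl2 (10 mol%), K3PO4 (aq), THF/DMF, rt to 50 °C
Reagents that add atoms: none (9-BBN leaves with boron)
Why: Anti-Markovnikov hydroboration of the vinyl group gives the C2–CH2CH2–B(9-BBN) species. Suzuki coupling then joins C5 to C6 with retention of the E geometry, and C2 is not touched. Reaction type: hydroboration, then B-alkyl Suzuki–Miyaura coupling.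

Step 13
Reactants: **17**
Product: **18** sargachromanol C
Conditions: TBAF, AcOH, THF, 0 °C
Reagents that add atoms: none
Why: Fluoride cleaves the aryl silyl ether and leaves the allylic alcohol, the alkenes and the chroman intact. Reaction type: silyl ether deprotection.

**Compound list**

| # | Name | SMILES | Role |
|---|---|---|---|
| 1 | 2-methylhydroquinone | Cc1cc(O)ccc1O | starting material |
| 2 | 4-(TBSO)-2-methylphenol | Cc1cc(O[Si](C)(C)C(C)(C)C)ccc1O | intermediate |
| 3 | 5-(TBSO)-2-hydroxy-3-methylbenzaldehyde | Cc1cc(O[Si](C)(C)C(C)(C)C)cc(C=O)c1O | intermediate |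
| 4 | 1-(triphenylphosphoranylidene)propan-2-one | CC(=O)C=P(c1ccccc1)(c1ccccc1)c1ccccc1 | starting material |
| 5 | (E)-enone | CC(=O)/C=C/c1cc(O[Si](C)(C)C(C)(C)C)cc(C)c1O | intermediate |
| 6 | aryl butanone | CC(=O)CCc1cc(O[Si](C)(C)C(C)(C)C)cc(C)c1O | intermediate |
| 7 | ethyltriphenylphosphonium bromide | CC[P+](c1ccccc1)(c1ccccc1)c1ccccc1.[Br-] | starting material |
| 8 | (E)-alkenyl phenol | C/C=C(\C)CCc1cc(O[Si](C)(C)C(C)(C)C)cc(C)c1O | intermediate |
| 9 | (S)-6-(TBSO)-2,8-dimethyl-2-vinylchroman | C=C[C@]1(C)CCc2cc(O[Si](C)(C)C(C)(C)C)cc(C)c2O1 | intermediate |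
| 10 | pent-4-yn-1-ol | C#CCCCO | starting material |
| 11 | (E)-5-iodo-4-methylpent-4-en-1-ol | I/C=C(\C)CCCO | intermediate |
| 12 | (E)-5-iodo-4-methylpent-4-enal | I/C=C(\C)CCC=O | intermediate |
| 13 | 2-(triphenylphosphoranylidene)propanal | CC(C=O)=P(c1ccccc1)(c1ccccc1)c1ccccc1 | starting material |
| 14 | (2E,6E)-8-iodo-2,6-dimethylocta-2,6-dienal | O=C/C(C)=C/CC/C(C)=C/I | intermediate |
| 15 | (R)-allyl carbinol vinyl iodide | C=CC[C@@H](O)/C(C)=C/CC/C(C)=C/I | intermediate |
| 16 | (R)-prenyl carbinol vinyl iodide | CC(C)=CC[C@@H](O)/C(C)=C/CC/C(C)=C/I | intermediate |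
| 17 | TBS-protected sargachromanol C | CC(C)=CC[C@@H](O)/C(C)=C/CC/C(C)=C/CC[C@]1(C)CCc2cc(O[Si](C)(C)C(C)(C)C)cc(C)c2O1 | intermediate |
| 18 | sargachromanol C | CC(C)=CC[C@@H](O)/C(C)=C/CC/C(C)=C/CC[C@]1(C)CCc2cc(O)cc(C)c2O1 | target |

Name for **15**: (R,E,E)-1-iodo-2,6-dimethyl-undeca-1,5,10-trien-7-ol carbon skeleton as drawn in the SMILES (allyl in place of prenyl).

**Step count:** 13 steps in total. The longest linear sequence is 8 steps (1→2→3→4→5→6→12→13).

**Three steps most likely to fail**
1. **Step 6, the enantioselective Wacker cyclization.** The ee depends on alkene geometry and on the ligand, and the hindered quaternary centre may give low yield. Fallback: form **9** by Pd-catalysed asymmetric allylic etherification (DYKAT) of an o-vinylphenol with isoprene monoepoxide, then ring-closing metathesis, hydrogenation, oxidation and Wittig methylenation. Alternatively, make racemic **9** by acid cyclization and separate by preparative chiral HPLC.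
2. **Step 10, the Brown allylation of the α-methyl enal.** The ee may be only about 85–90%, and the facial sense is assigned from a model. Fallback: add racemic allylMgBr to **14** and resolve the allylic alcohol by Sharpless kinetic resolution or lipase acylation. Another option is CBS reduction of the corresponding prenyl enone.
3. **Step 12, the B-alkyl Suzuki coupling.** The trisubstituted, hindered vinyl iodide carries a free allylic alcohol, and the aryl silyl ether may partly cleave. Fallback: Schwartz hydrozirconation of **9**, transmetalation to Zn, and Pd-catalysed Negishi coupling with **16**.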